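(Readings and results are calculated on assumed constants.)

The vessel is closed and stirred, the gas is held at a saturation concentration of 54 mM, and none of it is in solution at the start.

common to all: gas 54 mM (held)
- theta: starting material 0.15 M; temperature 25 °C; run made earlier
- east: starting material 0.10 M; temperature 25 °C; time 15 h
- north: starting material 0.10 M; at 25 °C until 3.0 h, from then on at 55 °C; time 15 h
- west: starting material 0.10 M; temperature 55 °C; time 15 h

- theta (time / min: target / %, starting material / %): 5.00: 0.2, 98.1; 15.0: 1.5, 96.1; 25.0: 1.1, 96.2; 40.0: 5.0, 93.7; 50.0: 4.0, 92.3; 80.0: 8.9, 87.2; 90.0: 11.1, 86.6

(each reading ± 0.5 percentage points)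

- at the start none of the gas is in solution
- the earlier runs do not show what temperature does; that part of a forecast is a guess

* the flask that comes out highest in amount of target, in percent of the starting material charged, or "all alike" when all lie within 1.5 percentage points (east / north / west / all alike)
* target at the end, in percent of the starting material charged, east
* target at the end, in percent of the starting material charged, north
* target at the end, in percent of the starting material charged, west

How fast did the theta run use its charge? The last reading, at 90.0 min, showed 13.4% of 0.15 M gone. With a single concentration the readings leave the order open, so I made a bet: that gas crossing into solution paces the run, as a rate-limiting supply. From that reading I took F = 0.0134 M h⁻¹ as the feed, on this bet the starting material used per litre and hour whatever the charge.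

Does the east charge last? At F, 0.10 M is used in 7.46 h, about half of the 15 h allowed, so I expected east to finish.

What does the used material become? The last readings of the theta run left 2.3 percentage points missing from the balance, a small correction, and gave target as s = 82.8% of what was used. From that reading I put east near 82.8%. The theta run says nothing about heat, but if F paces the flasks, heat need not shorten the 7.46 h in north and west. My guess was that heat lowers s, so I put east first.

The forecast differed: north highest, with 72% in east, 91% in north and 89% in west. It noted: “Order in starting material is unknown, since there is only one concentration”.

The flasks gave 85.9% in east, 69.2% in north and 59.9% in west, so east stood highest.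

    starting material ⇌ tautomer (K = 0.0210, k = 9.30 h⁻¹, Ea = 84.0 kJ mol⁻¹, ΔH = −17.0 kJ mol⁻¹)
    starting material + reagent → isomer of the product (k = 4.00 L mol⁻¹ h⁻¹, Ea = 76.0 kJ mol⁻¹)
    reagent + tautomer → target (k = 1200 L mol⁻¹ h⁻¹, Ea = 54.0 kJ mol⁻¹)
    gas ⇌ reagent, rate k4*(csat - [reagent]) (kL = 0.290 h⁻¹)
    2 reagent → homo dimer (k = 1.00 L mol⁻¹ h⁻¹, Ea = 73.0 kJ mol⁻¹)
    (constants at 25 °C)

East held 17.1% of its starting material at 7.50 h, against the 7.46 h reckoned from F, and 0.0504% at 15.0 h. In west at 6.33 h, reagent went to target 1.5 times as fast as to isomer of the product, and west ended with 59.9% target and 40.1% isomer of the product. A neighbour of west charged at 0.40 M needs 29.9 h at F, twice the 15 h allowed, which leaves 49.8% of its starting material; the neighbour still held 41% at 15.0 h.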